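**Plan**

- Retrosynthesis: the butenolide is cut at its C4–CH2OH bond (cross-coupling) and its C3–C4 bond (Dieckmann closure of an α-acetoxy ester). The chain is cut at the =CH–CH2 bond next to the lactone (alkenyl metal plus a glycidic ester), at both C–C bonds of the hydroxymethyl-bearing alkene carbon (carbomagnesiation of a propargylic alkoxide), at the =CH–CH2 and C–CH3 bonds of the methyl-bearing alkene (carboalumination, epoxide opening) and at the ring–CH2 bond. The carbocycle is cut last, at CH2–CMe2 and at the ring C=C.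
- Forward: the six-membered ring is made first, in one operation, from two simple carbonyl compounds; the chain is then grown outwards from the ring in C4, C1, C2, C3 and C3 units; the lactone ring is closed in step 13 and receives its CH2OH in step 15.
- Feature that allows the ring event: in the cyclohexene the carbinol carbon and the chain-bearing sp2 carbon stand 1,3 across the methyl-bearing sp2 carbon, the pattern of an enolised 2-methyl-1,3-diketone. The CMe2 carbon next to the chain-bearing carbon is then an ester α-carbon, and the two ring CH2 groups are the vinyl group of a vinyl ketone.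
- Helper: an oxygen on the chain-bearing ring carbon (absent from the target) makes the closure a Claisen acylation with only one possible regiochemistry; it is removed in step 3, when the side chain enters at that carbon.
- Stereochemistry: ring carbinol (S) by catalyst-controlled ketone reduction; lactone carbon (S) from the chiral pool; (E)-alkene by syn-carboalumination; (Z)-alkene by chelation-controlled anti-carbomagnesiation. The two remote stereocentres are set independently.

Key step: step 1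

Remark: TBS is tert-butyldimethylsilyl and TBSO its ether oxygen; 4-bromo-1-(trimethylsilyl)but-1-yne, methyl (S)-glycidate and (tributylstannyl)methanol are taken as purchasable.

**Route**

Step 1
Reactants: 1 methyl isobutyrate; 2 ethyl vinyl ketone (pent-1-en-3-one)
Product: 4 2,4,4-trimethylcyclohexane-1,3-dione, via keto ester enolate 3 (not isolated)
Conditions: LiN(i-Pr)2, THF, −78 °C; 2, −78 → 0 °C; KOt-Bu, 0 → 25 °C; aq. HCl
Reagents that add atoms: none
Why: Michael–Claisen annulation, the closest known reaction type being the one-pot synthesis of cyclohexane-1,3-diones from an enolate and an acrylic acceptor: the lithium enolate of 1 adds in conjugate fashion to the unsubstituted vinyl carbon of 2 and so makes the CH2–CMe2 bond (keto ester 3, kept as its enolate). With KOt-Bu the enolate equilibrates to the ethyl-side α-carbon, which attacks the ester carbonyl in a 6-exo-trig intramolecular Claisen (Dieckmann-type) closure that makes the second ring bond and expels methoxide. The six-membered carbocycle is the only ring closed, and no stereocentre is created, because the methyl-bearing carbon of the 2-methyl-1,3-dione is enolised towards the former ester carbon (the future ring C=C). The step needs 1,4- instead of 1,2-addition and a single acylation mode: the hindered α,α-disubstituted ester enolate adds reversibly at the carbonyl but irreversibly at the terminal CH2, the only other ketone enolate could close nothing but a four-membered ring, and the ester as electrophile avoids any aldol onto a hindered ketone. Deprotonation of the acidic 1,3-dione by the alkoxide set free should drive the sequence to completion.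

Step 2
Reactants: 4 2,4,4-trimethylcyclohexane-1,3-dione
Product: 5 3-isobutoxy-2,6,6-trimethylcyclohex-2-en-1-one
Conditions: isobutanol, p-TsOH·H2O (cat.), toluene, reflux, Dean–Stark trap
Reagents that add atoms: isobutanol CC(C)CO
Why: Acid-catalysed enol etherification (vinylogous ester formation) should take place at the carbonyl remote from the gem-dimethyl group for steric reasons, so that the remaining ketone is the one next to the quaternary carbon.

Step 3
Reactants: 5 3-isobutoxy-2,6,6-trimethylcyclohex-2-en-1-one; 6 4-bromo-1-(trimethylsilyl)but-1-yne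
Product: 9 2,4,4-trimethyl-3-[4-(trimethylsilyl)but-3-yn-1-yl]cyclohex-2-en-1-one, via Grignard reagent 7 (not isolated), via magnesium alkoxide 8 (not isolated)
Conditions: 6, Mg, THF, 40 °C; 5, LaCl3·2LiCl (30 mol %), 0 °C; 1 M HCl, THF, 25 °C
Reagents that add atoms: water O
Why: Stork–Danheiser sequence, in which 1,2-addition to the ketone of the vinylogous ester and acid hydrolysis with allylic transposition place the chain on the sp2 carbon next to the quaternary carbon and the carbonyl on the future carbinol carbon, the helper oxygen leaving as water.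

Step 4
Reactants: 9 2,4,4-trimethyl-3-[4-(trimethylsilyl)but-3-yn-1-yl]cyclohex-2-en-1-one
Product: 10 (S)-2,4,4-trimethyl-3-[4-(trimethylsilyl)but-3-yn-1-yl]cyclohex-2-en-1-ol
Conditions: (R)-2-methyl-CBS-oxazaborolidine (20 mol %), catecholborane, toluene, −78 °C; MeOH, then aq. NaOH
Reagents that add atoms: none
Why: Corey–Bakshi–Shibata reduction, in which the oxazaborolidine–borane complex binds the ketone with the methyl-substituted alkenyl carbon as the large group and delivers hydride to one face, which with the (R)-catalyst should give the (S)-allylic alcohol.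

Step 5
Reactants: 10 (S)-2,4,4-trimethyl-3-[4-(trimethylsilyl)but-3-yn-1-yl]cyclohex-2-en-1-ol
Product: 11 (S)-3-(but-3-yn-1-yl)-2,4,4-trimethylcyclohex-2-en-1-ol
Conditions: K2CO3 (cat.), MeOH, 25 °C
Reagents that add atoms: none
Why: Base-catalysed methanolysis of the alkynyl C–Si bond (protodesilylation) should free the terminal alkyne without touching the allylic alcohol.

Step 6
Reactants: 11 (S)-3-(but-3-yn-1-yl)-2,4,4-trimethylcyclohex-2-en-1-ol
Product: 12 (S)-3-(but-3-yn-1-yl)-1-(TBSO)-2,4,4-trimethylcyclohex-2-ene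
Conditions: TBSCl, imidazole, DMF, 25 °C
Reagents that add atoms: tert-butyldimethylsilyl chloride CC(C)(C)[Si](C)(C)Cl
Why: Silyl ether formation masks the secondary allylic alcohol against the organometallic steps that follow.

Step 7
Reactants: 12 (S)-3-(but-3-yn-1-yl)-1-(TBSO)-2,4,4-trimethylcyclohex-2-ene; 13 ethylene oxide
Product: 16 (E)-6-[(S)-3-(TBSO)-2,6,6-trimethylcyclohex-1-en-1-yl]-4-methylhex-3-en-1-ol, via alkenylalane 14 (not isolated), via lithium alanate 15 (not isolated)
Conditions: Me3Al, (C5H5)2ZrCl2 (25 mol %), CH2Cl2, 25 °C; n-BuLi, THF, −78 °C; 13, −78 → 0 °C; aq. potassium sodium tartrate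
Reagents that add atoms: trimethylaluminium C[Al](C)C
Why: Zirconium-catalysed syn-carboalumination (Negishi carboalumination) puts methyl on the internal and aluminium on the terminal alkyne carbon, and the derived alanate opens the epoxide with retention at the alkenyl carbon, which fixes the (E)-trisubstituted alkene.

Step 8
Reactants: 16 (E)-6-[(S)-3-(TBSO)-2,6,6-trimethylcyclohex-1-en-1-yl]-4-methylhex-3-en-1-ol
Product: 17 (S)-3-[(E)-6-bromo-3-methylhex-3-en-1-yl]-1-(TBSO)-2,4,4-trimethylcyclohex-2-ene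
Conditions: CBr4, PPh3, CH2Cl2, 0 °C
Reagents that add atoms: carbon tetrabromide BrC(Br)(Br)Br
Why: The Appel reaction converts the primary homoallylic alcohol into the bromide under neutral conditions that spare the allylic silyl ether.

Step 9
Reactants: 17 (S)-3-[(E)-6-bromo-3-methylhex-3-en-1-yl]-1-(TBSO)-2,4,4-trimethylcyclohex-2-ene; 18 propargyl alcohol (prop-2-yn-1-ol)
Product: 22 (Z)-3-iodo-2-{(E)-6-[(S)-3-(TBSO)-2,6,6-trimethylcyclohex-1-en-1-yl]-4-methylhex-3-en-1-yl}prop-2-en-1-ol, via Grignard reagent 19 (not isolated), via bromomagnesium propynolate 20 (not isolated), via alkenylmagnesium chelate 21 (not isolated)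
Conditions: 17, Mg, THF, 40 °C; 18, EtMgBr, THF, 0 °C; both solutions combined, CuBr·SMe2 (15 mol %), −10 → 25 °C; I2, −30 °C; H2O
Reagents that add atoms: iodine II
Why: Copper-catalysed anti-carbomagnesiation of the propargylic magnesium alkoxide puts the alkyl group on the carbon next to CH2O and magnesium on the terminal carbon in a five-membered chelate, so that iodinolysis with retention should give the alkenyl iodide cis to CH2OH, which is the alkene geometry of the target.

Step 10
Reactants: 22 (Z)-3-iodo-2-{(E)-6-[(S)-3-(TBSO)-2,6,6-trimethylcyclohex-1-en-1-yl]-4-methylhex-3-en-1-yl}prop-2-en-1-ol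
Product: 23 (S)-3-[(3E,7Z)-8-iodo-3-methyl-7-(TBSO-methyl)octa-3,7-dien-1-yl]-1-(TBSO)-2,4,4-trimethylcyclohex-2-ene
Conditions: TBSCl, imidazole, DMF, 25 °C
Reagents that add atoms: tert-butyldimethylsilyl chloride CC(C)(C)[Si](C)(C)Cl
Why: Silyl ether formation protects the primary allylic alcohol before halogen–metal exchange.

Step 11
Reactants: 23 (S)-3-[(3E,7Z)-8-iodo-3-methyl-7-(TBSO-methyl)octa-3,7-dien-1-yl]-1-(TBSO)-2,4,4-trimethylcyclohex-2-ene; 24 methyl (S)-glycidate
Product: 27 methyl (2S,4Z,8E)-2-hydroxy-9-methyl-5-(TBSO-methyl)-11-[(S)-3-(TBSO)-2,6,6-trimethylcyclohex-1-en-1-yl]undeca-4,8-dienoate, via alkenyllithium 25 (not isolated), via alkenylmagnesium bromide 26 (not isolated)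
Conditions: t-BuLi, Et2O, −78 °C; MgBr2·OEt2, −78 °C; CuBr·SMe2 (10 mol %), 24, THF, −40 °C; H2O
Reagents that add atoms: none
Why: Iodine–lithium exchange with retention, transmetalation to the alkenyl Grignard reagent and copper-catalysed SN2 opening of the glycidic ester at its CH2 carbon form the allylic C–C bond and carry the (S)-carbinol carbon over unchanged from the chiral pool.

Step 12
Reactants: 27 methyl (2S,4Z,8E)-2-hydroxy-9-methyl-5-(TBSO-methyl)-11-[(S)-3-(TBSO)-2,6,6-trimethylcyclohex-1-en-1-yl]undeca-4,8-dienoate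
Product: 28 methyl (2S,4Z,8E)-2-acetoxy-9-methyl-5-(TBSO-methyl)-11-[(S)-3-(TBSO)-2,6,6-trimethylcyclohex-1-en-1-yl]undeca-4,8-dienoate
Conditions: Ac2O, pyridine, DMAP (cat.), CH2Cl2, 25 °C
Reagents that add atoms: acetic anhydride CC(=O)OC(C)=O
Why: DMAP-catalysed acetylation of the secondary alcohol brings in the two carbons that become C2 and C3 of the lactone.

Step 13
Reactants: 28 methyl (2S,4Z,8E)-2-acetoxy-9-methyl-5-(TBSO-methyl)-11-[(S)-3-(TBSO)-2,6,6-trimethylcyclohex-1-en-1-yl]undeca-4,8-dienoate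
Product: 29 (S)-4-hydroxy-5-{(2Z,6E)-7-methyl-3-(TBSO-methyl)-9-[(S)-3-(TBSO)-2,6,6-trimethylcyclohex-1-en-1-yl]nona-2,6-dien-1-yl}furan-2(5H)-one
Conditions: LiN(SiMe3)2, THF, −78 → 0 °C; aq. HCl to pH 3
Reagents that add atoms: none
Why: Dieckmann (intramolecular Claisen) condensation of the acetate enolate onto the neighbouring methyl ester closes the five-membered ring as the tetronic acid, kinetic deprotonation of the acetate methyl group leaving the carbinol carbon untouched.

Step 14
Reactants: 29 (S)-4-hydroxy-5-{(2Z,6E)-7-methyl-3-(TBSO-methyl)-9-[(S)-3-(TBSO)-2,6,6-trimethylcyclohex-1-en-1-yl]nona-2,6-dien-1-yl}furan-2(5H)-one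
Product: 30 (S)-5-oxo-2-{(2Z,6E)-7-methyl-3-(TBSO-methyl)-9-[(S)-3-(TBSO)-2,6,6-trimethylcyclohex-1-en-1-yl]nona-2,6-dien-1-yl}-2,5-dihydrofuran-3-yl trifluoromethanesulfonate
Conditions: Tf2O, i-Pr2NEt, CH2Cl2, −78 °C
Reagents that add atoms: trifluoromethanesulfonic anhydride O=S(=O)(OS(=O)(=O)C(F)(F)F)C(F)(F)F
Why: O-sulfonylation of the vinylogous acid (enol triflate formation) turns the 4-hydroxy group into a leaving group for cross-coupling.

Step 15
Reactants: 30 (S)-5-oxo-2-{(2Z,6E)-7-methyl-3-(TBSO-methyl)-9-[(S)-3-(TBSO)-2,6,6-trimethylcyclohex-1-en-1-yl]nona-2,6-dien-1-yl}-2,5-dihydrofuran-3-yl trifluoromethanesulfonate; 31 (tributylstannyl)methanol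
Product: 32 (S)-4-(hydroxymethyl)-5-{(2Z,6E)-7-methyl-3-(TBSO-methyl)-9-[(S)-3-(TBSO)-2,6,6-trimethylcyclohex-1-en-1-yl]nona-2,6-dien-1-yl}furan-2(5H)-one
Conditions: Pd(PPh3)4 (5 mol %), LiCl, 1,4-dioxane, 90 °C
Reagents that add atoms: none
Why: Stille coupling of the electron-poor enol triflate with the hydroxymethylstannane installs the CH2OH group at C4 of the butenolide under neutral conditions that should leave the lactone stereocentre intact.

Step 16
Reactants: 32 (S)-4-(hydroxymethyl)-5-{(2Z,6E)-7-methyl-3-(TBSO-methyl)-9-[(S)-3-(TBSO)-2,6,6-trimethylcyclohex-1-en-1-yl]nona-2,6-dien-1-yl}furan-2(5H)-one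
Product: 33 (S)-4-(hydroxymethyl)-5-{(2Z,6E)-3-(hydroxymethyl)-9-[(S)-3-hydroxy-2,6,6-trimethylcyclohex-1-en-1-yl]-7-methylnona-2,6-dien-1-yl}furan-2(5H)-one
Conditions: HF·pyridine, pyridine, THF, 0 → 25 °C
Reagents that add atoms: none
Why: Fluoride-mediated cleavage of both silyl ethers (desilylation), buffered with pyridine to spare the acid-sensitive allylic alcohol and the base-sensitive butenolide, should give the target.

**Compound list**

1 | methyl isobutyrate | COC(=O)C(C)C | starting material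
2 | ethyl vinyl ketone (pent-1-en-3-one) | CCC(=O)C=C | starting material
3 | methyl 2,2-dimethyl-5-oxoheptanoate (present as its enolate) | CCC(=O)CCC(C)(C)C(=O)OC | intermediate (not isolated)
4 | 2,4,4-trimethylcyclohexane-1,3-dione | CC1C(=O)CCC(C)(C)C1=O | intermediate
5 | 3-isobutoxy-2,6,6-trimethylcyclohex-2-en-1-one | CC1=C(OCC(C)C)CCC(C)(C)C1=O | intermediate
6 | 4-bromo-1-(trimethylsilyl)but-1-yne | C[Si](C)(C)C#CCCBr | starting material
7 | [4-(trimethylsilyl)but-3-yn-1-yl]magnesium bromide | C[Si](C)(C)C#CCC[Mg]Br | intermediate (not isolated)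
8 | bromomagnesium 3-isobutoxy-2,6,6-trimethyl-1-[4-(trimethylsilyl)but-3-yn-1-yl]cyclohex-2-en-1-olate | CC1=C(OCC(C)C)CCC(C)(C)C1(O[Mg]Br)CCC#C[Si](C)(C)C | intermediate (not isolated)
9 | 2,4,4-trimethyl-3-[4-(trimethylsilyl)but-3-yn-1-yl]cyclohex-2-en-1-one | CC1=C(CCC#C[Si](C)(C)C)C(C)(C)CCC1=O | intermediate
10 | (S)-2,4,4-trimethyl-3-[4-(trimethylsilyl)but-3-yn-1-yl]cyclohex-2-en-1-ol | CC1=C(CCC#C[Si](C)(C)C)C(C)(C)CC[C@@H]1O | intermediate
11 | (S)-3-(but-3-yn-1-yl)-2,4,4-trimethylcyclohex-2-en-1-ol | CC1=C(CCC#C)C(C)(C)CC[C@@H]1O | intermediate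
12 | (S)-3-(but-3-yn-1-yl)-1-(tert-butyldimethylsilyloxy)-2,4,4-trimethylcyclohex-2-ene | CC1=C(CCC#C)C(C)(C)CC[C@@H]1O[Si](C)(C)C(C)(C)C | intermediate
13 | ethylene oxide (oxirane) | C1CO1 | starting material
14 | (E)-alkenyl(dimethyl)alane from 12 (methyl and aluminium cis) | CC1=C(CC/C(C)=C/[Al](C)C)C(C)(C)CC[C@@H]1O[Si](C)(C)C(C)(C)C | intermediate (not isolated)
15 | lithium (E)-alkenyl(butyl)dimethylaluminate | [Li+].CC1=C(CC/C(C)=C/[Al-](C)(C)CCCC)C(C)(C)CC[C@@H]1O[Si](C)(C)C(C)(C)C | intermediate (not isolated)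
16 | (E)-6-[(S)-3-(tert-butyldimethylsilyloxy)-2,6,6-trimethylcyclohex-1-en-1-yl]-4-methylhex-3-en-1-ol | CC1=C(CC/C(C)=C/CCO)C(C)(C)CC[C@@H]1O[Si](C)(C)C(C)(C)C | intermediate
17 | (S)-3-[(E)-6-bromo-3-methylhex-3-en-1-yl]-1-(tert-butyldimethylsilyloxy)-2,4,4-trimethylcyclohex-2-ene | CC1=C(CC/C(C)=C/CCBr)C(C)(C)CC[C@@H]1O[Si](C)(C)C(C)(C)C | intermediate
18 | propargyl alcohol (prop-2-yn-1-ol) | C#CCO | starting material
19 | Grignard reagent of 17 | CC1=C(CC/C(C)=C/CC[Mg]Br)C(C)(C)CC[C@@H]1O[Si](C)(C)C(C)(C)C | intermediate (not isolated)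
20 | bromomagnesium prop-2-yn-1-olate | C#CCO[Mg]Br | intermediate (not isolated)
21 | chelated (Z)-alkenylmagnesium alkoxide (magnesium cis to CH2O) | CC1=C(CC/C(C)=C/CC/C(=C/[Mg]Br)CO[Mg]Br)C(C)(C)CC[C@@H]1O[Si](C)(C)C(C)(C)C | intermediate (not isolated)
22 | (Z)-3-iodo-2-{(E)-6-[(S)-3-(tert-butyldimethylsilyloxy)-2,6,6-trimethylcyclohex-1-en-1-yl]-4-methylhex-3-en-1-yl}prop-2-en-1-ol | CC1=C(CC/C(C)=C/CC/C(=C/I)CO)C(C)(C)CC[C@@H]1O[Si](C)(C)C(C)(C)C | intermediate
23 | (S)-3-[(3E,7Z)-8-iodo-3-methyl-7-(tert-butyldimethylsilyloxymethyl)octa-3,7-dien-1-yl]-1-(tert-butyldimethylsilyloxy)-2,4,4-trimethylcyclohex-2-ene | CC1=C(CC/C(C)=C/CC/C(=C/I)CO[Si](C)(C)C(C)(C)C)C(C)(C)CC[C@@H]1O[Si](C)(C)C(C)(C)C | intermediate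
24 | methyl (S)-glycidate (methyl (2S)-oxirane-2-carboxylate) | COC(=O)[C@@H]1CO1 | starting material
25 | (Z)-alkenyllithium from 23 | CC1=C(CC/C(C)=C/CC/C(=C/[Li])CO[Si](C)(C)C(C)(C)C)C(C)(C)CC[C@@H]1O[Si](C)(C)C(C)(C)C | intermediate (not isolated)
26 | (Z)-alkenylmagnesium bromide from 25 | CC1=C(CC/C(C)=C/CC/C(=C/[Mg]Br)CO[Si](C)(C)C(C)(C)C)C(C)(C)CC[C@@H]1O[Si](C)(C)C(C)(C)C | intermediate (not isolated)
27 | methyl (2S,4Z,8E)-2-hydroxy-9-methyl-5-(tert-butyldimethylsilyloxymethyl)-11-[(S)-3-(tert-butyldimethylsilyloxy)-2,6,6-trimethylcyclohex-1-en-1-yl]undeca-4,8-dienoate | CC1=C(CC/C(C)=C/CC/C(=C/C[C@H](O)C(=O)OC)CO[Si](C)(C)C(C)(C)C)C(C)(C)CC[C@@H]1O[Si](C)(C)C(C)(C)C | intermediate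
28 | methyl (2S,4Z,8E)-2-acetoxy-9-methyl-5-(tert-butyldimethylsilyloxymethyl)-11-[(S)-3-(tert-butyldimethylsilyloxy)-2,6,6-trimethylcyclohex-1-en-1-yl]undeca-4,8-dienoate | CC1=C(CC/C(C)=C/CC/C(=C/C[C@H](OC(C)=O)C(=O)OC)CO[Si](C)(C)C(C)(C)C)C(C)(C)CC[C@@H]1O[Si](C)(C)C(C)(C)C | intermediate
29 | (S)-4-hydroxy-5-{(2Z,6E)-7-methyl-3-(tert-butyldimethylsilyloxymethyl)-9-[(S)-3-(tert-butyldimethylsilyloxy)-2,6,6-trimethylcyclohex-1-en-1-yl]nona-2,6-dien-1-yl}furan-2(5H)-one (tetronic acid) | CC1=C(CC/C(C)=C/CC/C(=C/C[C@@H]2OC(=O)C=C2O)CO[Si](C)(C)C(C)(C)C)C(C)(C)CC[C@@H]1O[Si](C)(C)C(C)(C)C | intermediate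
30 | 4-trifluoromethanesulfonate of 29 | CC1=C(CC/C(C)=C/CC/C(=C/C[C@@H]2OC(=O)C=C2OS(=O)(=O)C(F)(F)F)CO[Si](C)(C)C(C)(C)C)C(C)(C)CC[C@@H]1O[Si](C)(C)C(C)(C)C | intermediate
31 | (tributylstannyl)methanol | OC[Sn](CCCC)(CCCC)CCCC | starting material
32 | (S)-4-(hydroxymethyl)-5-{(2Z,6E)-7-methyl-3-(tert-butyldimethylsilyloxymethyl)-9-[(S)-3-(tert-butyldimethylsilyloxy)-2,6,6-trimethylcyclohex-1-en-1-yl]nona-2,6-dien-1-yl}furan-2(5H)-one | CC1=C(CC/C(C)=C/CC/C(=C/C[C@@H]2OC(=O)C=C2CO)CO[Si](C)(C)C(C)(C)C)C(C)(C)CC[C@@H]1O[Si](C)(C)C(C)(C)C | intermediate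
33 | (S)-4-(hydroxymethyl)-5-{(2Z,6E)-3-(hydroxymethyl)-9-[(S)-3-hydroxy-2,6,6-trimethylcyclohex-1-en-1-yl]-7-methylnona-2,6-dien-1-yl}furan-2(5H)-one | CC1=C(CC/C(C)=C/CC/C(=C/C[C@@H]2OC(=O)C=C2CO)CO)C(C)(C)CC[C@@H]1O | target

**Step count and risks**

Total step count: 16. Longest linear sequence: 16 steps (1 and 2 to 33).

The three steps most likely to fail:

1. Step 9 (carbomagnesiation). The primary alkyl Grignard reagent may be consumed by protonation and homocoupling faster than it adds across the alkynol, and incomplete chelation would lower the geometric purity of the alkenyl iodide. The fallback sets out from 17 and comes back at 23. The Grignard reagent 19 would be acylated with N-methoxy-N-methyl-2-(tert-butyldimethylsilyloxy)acetamide (Weinreb ketone synthesis) to the α-silyloxy ketone (E)-6-methyl-1-(TBSO)-8-[(S)-3-(TBSO)-2,6,6-trimethylcyclohex-1-en-1-yl]oct-5-en-2-one F1. Stork–Zhao iodomethylenation of the ketone ([Ph3PCH2I]I, NaN(SiMe3)2, THF, −78 °C) should then give 23 directly, since α-alkoxy ketones are known to place the ylide substituent cis to the CH2O group.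

2. Step 3 (addition to the vinylogous ester). Deprotonation of the vinylogous ester at its γ-CH2 and steric shielding of the carbonyl by the adjacent quaternary carbon may return starting material instead of the adduct. The fallback sets out from 5 and comes back at 12. Allylmagnesium bromide, which adds to hindered ketones through a cyclic six-membered transition state, would be used in the same addition–hydrolysis sequence to give 3-allyl-2,4,4-trimethylcyclohex-2-en-1-one F2. Reduction as in step 4 would give (S)-3-allyl-2,4,4-trimethylcyclohex-2-en-1-ol F3, and silylation as in step 6 the TBS ether of that alcohol F4. Hydroboration of the terminal alkene with 9-BBN and oxidation (H2O2, NaOH) would give 3-[(S)-3-(TBSO)-2,6,6-trimethylcyclohex-1-en-1-yl]propan-1-ol F5, and Dess–Martin oxidation 3-[(S)-3-(TBSO)-2,6,6-trimethylcyclohex-1-en-1-yl]propanal F6. Ohira–Bestmann homologation (dimethyl (1-diazo-2-oxopropyl)phosphonate, K2CO3, MeOH) would then give the alkyne 12.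

3. Step 13 (Dieckmann closure). The amide base may remove the proton at the carbinol carbon (α to the methyl ester) in competition with the acetate methyl group, which would erode the configuration of the lactone stereocentre before ring closure. The fallback sets out from 27 and comes back at 29. Alcohol 27 would be esterified with allyl hydrogen malonate (DCC, DMAP, CH2Cl2) to the allyl malonate ester of 27 F7. Its doubly activated methylene should close the ring under mild base (Cs2CO3, DMF, 25 °C) to the 3-(allyloxycarbonyl)tetronic acid F8. Pd(PPh3)4 with morpholine would remove the allyl ester, and the free acid should lose carbon dioxide to give 29.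

Further compounds
F1 | step 9 | (E)-6-methyl-1-(tert-butyldimethylsilyloxy)-8-[(S)-3-(tert-butyldimethylsilyloxy)-2,6,6-trimethylcyclohex-1-en-1-yl]oct-5-en-2-one | CC1=C(CC/C(C)=C/CCC(=O)CO[Si](C)(C)C(C)(C)C)C(C)(C)CC[C@@H]1O[Si](C)(C)C(C)(C)C
F2 | step 3 | 3-allyl-2,4,4-trimethylcyclohex-2-en-1-one | CC1=C(CC=C)C(C)(C)CCC1=O
F3 | step 3 | (S)-3-allyl-2,4,4-trimethylcyclohex-2-en-1-ol | CC1=C(CC=C)C(C)(C)CC[C@@H]1O
F4 | step 3 | (S)-3-allyl-1-(tert-butyldimethylsilyloxy)-2,4,4-trimethylcyclohex-2-ene | CC1=C(CC=C)C(C)(C)CC[C@@H]1O[Si](C)(C)C(C)(C)C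
F5 | step 3 | 3-[(S)-3-(tert-butyldimethylsilyloxy)-2,6,6-trimethylcyclohex-1-en-1-yl]propan-1-ol | CC1=C(CCCO)C(C)(C)CC[C@@H]1O[Si](C)(C)C(C)(C)C
F6 | step 3 | 3-[(S)-3-(tert-butyldimethylsilyloxy)-2,6,6-trimethylcyclohex-1-en-1-yl]propanal | CC1=C(CCC=O)C(C)(C)CC[C@@H]1O[Si](C)(C)C(C)(C)C
F7 | step 13 | allyl malonate ester of 27 (malonyl group on the secondary hydroxyl) | CC1=C(CC/C(C)=C/CC/C(=C/C[C@H](OC(=O)CC(=O)OCC=C)C(=O)OC)CO[Si](C)(C)C(C)(C)C)C(C)(C)CC[C@@H]1O[Si](C)(C)C(C)(C)C
F8 | step 13 | 3-(allyloxycarbonyl) derivative of tetronic acid 29 | CC1=C(CC/C(C)=C/CC/C(=C/C[C@@H]2OC(=O)C(C(=O)OCC=C)=C2O)CO[Si](C)(C)C(C)(C)C)C(C)(C)CC[C@@H]1O[Si](C)(C)C(C)(C)C
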